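**Plan**

- Retrosynthesis: remove the sulfate and unmask the arene; cut the bond between the two-carbon tether and the ring A methine (aldol logic, ring A as a regiodefined ketone enolate); cut the two ring B bonds made by a Diels–Alder reaction; cut the CH3–CH and ArCH2–C bonds of ring C.
- Forward: ring C is made first (step 1). Ring B is added by cycloaddition of methacrolein to the vinylcyclohexene derived from the ring C ketone, the alkene is moved into the ring fusion and the aldehyde is extended by one carbon. Ring A, made from the same enone, is joined last, followed by methylenation, arene unmasking, sulfation and desilylation.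
- Enabling feature: in ring C the CH(CH3) carbon is bonded to the quaternary carbon that carries CH3 and the 2,5-dioxygenated benzyl group (benzyl trans to the secondary methyl, the two methyls cis). This quaternary carbon is bonded to a ring-fusion alkene carbon that can be a former carbonyl carbon. That is the imprint of β-methylation and α-benzylation of 2-methylcyclohex-2-en-1-one.
- Stereochemistry: the ring C methine comes from the CuO2CC4H3S–phosphoramidite catalyst and the adjacent quaternary carbon from anti alkylation. The ring B quaternary carbon comes from the chiral oxazaborolidinium Diels–Alder catalyst. In ring A the carbinol comes from CBS reduction, the quaternary carbon from anti conjugate addition, and the methine from axial protonation at an enolisable centre.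

Key step: step 1

Remark: the aryl sulfate is written as the free acid, as in the target structure; it would be isolated and stored as its sodium salt because the free acid hydrolyses easily, and both are treated as the same compound.

**Route**

Step 1
Reactants: 1 2-methylcyclohex-2-en-1-one; 2 trimethylaluminium; 3 2,5-dimethoxybenzyl bromide
Product: 6 ring C ketone (2R,3S)-2-(2,5-dimethoxybenzyl)-2,3-dimethylcyclohexan-1-one, via dimethylaluminium enolate 4 (not isolated), via lithium trimethylaluminate enolate 5 (not isolated)
Conditions: CuO2CC4H3S (2 mol%), binaphthyl bis(1-phenylethyl)amine phosphoramidite ligand (4 mol%), Et2O, −30 °C; then MeLi, THF/HMPA, −30 → 0 °C; then 3, 0 → 23 °C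
Reagents that add atoms: none
Why: The phosphoramidite complex of monovalent copper formed from CuO2CC4H3S takes a methyl group from Me3Al and delivers it to the β-carbon of the enone through a π-complex and reductive elimination, leaving the regiodefined enolate 4; MeLi converts this sluggish enolate into the nucleophilic aluminate 5, which displaces bromide from the benzylic halide at the methyl-bearing α-carbon. The closest known reaction type is the enantioselective conjugate addition of trialkylaluminium reagents to 2-substituted cyclohexenones under CuO2CC4H3S–phosphoramidite catalysis, with alkylation of the enolate after ate-complex formation. No ring is closed; the CH3–CH and ArCH2–C bonds are formed. The methine (S) is set by the ligand, whose enantiomer is chosen for this sense, and the quaternary carbon (R) is set by the methine, because the electrophile approaches the enolate face opposite the new methyl, so that benzyl ends trans to it and the two methyls cis. The step needs C-alkylation at the substituted α-carbon without enolate equilibration; this is secured because the enolate is generated regiospecifically by the conjugate addition, is never protonated before it meets the reactive benzylic bromide, and the aryl methyl ethers are inert to all reagents present.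

Step 2
Reactants: 6 ring C ketone
Product: 7 enol triflate (5S,6R)-6-(2,5-dimethoxybenzyl)-5,6-dimethylcyclohex-1-en-1-yl trifluoromethanesulfonate
Conditions: KN(SiMe3)2, THF, −78 °C; then PhNTf2, −78 → 0 °C
Reagents that add atoms: N-phenylbis(trifluoromethanesulfonimide), O=S(=O)(N(c1ccccc1)S(=O)(=O)C(F)(F)F)C(F)(F)F
Why: Enol triflate formation by O-sulfonylation of the enolate made with KN(SiMe3)2 is regiospecific because only the CH2 flank of the carbonyl can be deprotonated, the other α-carbon being quaternary, and the β-methine is not affected.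

Step 3
Reactants: 7 enol triflate
Product: 8 diene 2-{[(1R,6S)-2-ethenyl-1,6-dimethylcyclohex-2-en-1-yl]methyl}-1,4-dimethoxybenzene
Conditions: Bu3SnCH=CH2, Pd(PPh3)4 (5 mol%), LiCl, THF, 65 °C
Reagents that add atoms: tributyl(vinyl)stannane, C=C[Sn](CCCC)(CCCC)CCCC
Why: Stille coupling of the enol triflate with the vinylstannane, with Pd(PPh3)4 as the source of zerovalent palladium and LiCl to assist transmetalation, is dependable even beside a quaternary carbon and gives the 2-vinylcyclohexene diene without touching a stereocentre.

Step 4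
Reactants: 8 diene; 9 methacrolein
Product: 10 Diels–Alder aldehyde (1S,5R,6S,8aR)-5-(2,5-dimethoxybenzyl)-1,5,6-trimethyl-1,2,3,5,6,7,8,8a-octahydronaphthalene-1-carbaldehyde
Conditions: oxazaborolidinium triflimide from (S)-α,α-diphenylprolinol, o-tolylboronic acid and HNTf2 (20 mol%), CH2Cl2, −78 → −40 °C
Reagents that add atoms: none
Why: Catalytic enantioselective Diels–Alder reaction with a cationic oxazaborolidine: the Lewis-acid-bound enal should add in the ortho sense (β-carbon to the vinyl CH2, α-carbon to the ring CH, as the terminal alkyl substituent of the diene dictates), and the configuration of the new formyl-bearing quaternary carbon depends only on which face of methacrolein is attacked, so it is set by the catalyst (the α-Re face must stay open, which the usual binding model assigns to the (S)-prolinol-derived catalyst), whereas the ring-fusion CH formed at the same time is uncontrolled and is removed in step 5.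

Step 5
Reactants: 10 Diels–Alder aldehyde
Product: 11 ring-fusion alkene aldehyde (1S,5R,6S)-5-(2,5-dimethoxybenzyl)-1,5,6-trimethyl-1,2,3,4,5,6,7,8-octahydronaphthalene-1-carbaldehyde
Conditions: TsOH·H2O (10 mol%), toluene, 70 °C
Reagents that add atoms: none
Why: Acid-catalysed alkene isomerisation through the tertiary ring-fusion cation should move the trisubstituted alkene to the tetrasubstituted position between the two fusion carbons, the thermodynamic site in this octalin, which deletes the uncontrolled fusion centre and leaves the two quaternary carbons and the methine untouched.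

Step 6
Reactants: 11 ring-fusion alkene aldehyde
Product: 12 enol ether (1R,5R,6S)-5-(2,5-dimethoxybenzyl)-1-(2-methoxyethenyl)-1,5,6-trimethyl-1,2,3,4,5,6,7,8-octahydronaphthalene (E/Z; E drawn)
Conditions: Ph3P(CH2OMe)Cl, KN(SiMe3)2, THF, 0 → 23 °C
Reagents that add atoms: (methoxymethyl)triphenylphosphonium chloride, COC[P+](c1ccccc1)(c1ccccc1)c1ccccc1.[Cl-]
Why: Wittig methoxymethylenation adds the second tether carbon to the hindered, non-enolisable aldehyde as an enol ether whose geometry does not matter.

Step 7
Reactants: 12 enol ether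
Product: 13 homologated aldehyde 2-[(1R,5R,6S)-5-(2,5-dimethoxybenzyl)-1,5,6-trimethyl-1,2,3,4,5,6,7,8-octahydronaphthalen-1-yl]acetaldehyde
Conditions: 2 M HCl, THF, 23 °C
Reagents that add atoms: water, O
Why: Acid-catalysed enol ether hydrolysis (C-protonation, hydration of the oxocarbenium ion, loss of methanol) runs in dilute acid at room temperature, which is too mild to protonate the tetrasubstituted alkene or cleave the aryl ethers.

Step 8
Reactants: 1 2-methylcyclohex-2-en-1-one
Product: 14 (S)-2-methylcyclohex-2-en-1-ol
Conditions: (R)-2-methyl-CBS-oxazaborolidine (10 mol%), BH3·SMe2, THF, −20 °C; aqueous work-up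
Reagents that add atoms: none
Why: Corey–Bakshi–Shibata reduction of the carbonyl group alone, in which the methyl-bearing alkene carbon plays the large group and the ring CH2 the small one, so that the (R)-catalyst should deliver hydride to the face giving the (S)-allylic alcohol with the six-membered ring and its alkene unchanged.

Step 9
Reactants: 14 (S)-2-methylcyclohex-2-en-1-ol
Product: 15 tert-butyldimethyl{[(1S)-2-methylcyclohex-2-en-1-yl]oxy}silane
Conditions: TBSCl, imidazole, DMF, 23 °C
Reagents that add atoms: tert-butyldimethylsilyl chloride, CC(C)(C)[Si](C)(C)Cl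
Why: Routine silylation of a secondary allylic alcohol gives an ether that later steers the conjugate addition and survives until the last step.

Step 10
Reactants: 15 allylic silyl ether
Product: 16 (S)-4-[(tert-butyldimethylsilyl)oxy]-3-methylcyclohex-2-en-1-one
Conditions: CrO3, 3,5-dimethylpyrazole, CH2Cl2, −20 °C
Reagents that add atoms: chromium trioxide, O=[Cr](=O)=O
Why: Allylic oxidation with the CrO3–3,5-dimethylpyrazole complex should convert the ring CH2 next to the alkene CH of the cyclohexene into the enone carbonyl, the other allylic ring position being shielded by its bulky silyloxy group, and the carbinol stereocentre is not involved.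

Step 11
Reactants: 16 silyloxy enone; 17 5-bromo-2-methylpent-2-ene
Product: 19 ring A silyl enol ether (3S,4S)-4-[(tert-butyldimethylsilyl)oxy]-3-methyl-3-(4-methylpent-3-en-1-yl)-1-[(trimethylsilyl)oxy]cyclohex-1-ene, via (4-methylpent-3-en-1-yl)magnesium bromide 18 (not isolated)
Conditions: 17, Mg, THF, 23 °C; then CuBr·SMe2 (10 mol%), Me3SiCl, HMPA, 16, THF, −78 → −40 °C; Et3N
Reagents that add atoms: chlorotrimethylsilane, C[Si](C)(C)Cl
Why: CuBr·SMe2-catalysed conjugate addition of a Grignard reagent accelerated by Me3SiCl builds the quaternary carbon on the β,β-disubstituted enone and traps the enolate regiospecifically as its silyl ether; the nucleophile enters anti to the adjacent silyloxy group, which places the homoprenyl chain trans to oxygen and the ring methyl cis to it.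

Step 12
Reactants: 19 ring A silyl enol ether; 13 homologated aldehyde
Product: 21 aldol adduct (β-hydroxy ketone linking ring A to the octalin tether), via ring A lithium enolate 20 (not isolated)
Conditions: MeLi, THF, 0 °C; then 13, −78 °C; NH4Cl
Reagents that add atoms: none
Why: Methyllithium cleaves the trimethylsilyl enol ether to the regiodefined lithium enolate, whose aldol addition to the unhindered aldehyde forms the bond between ring A and the tether; both new centres are removed in steps 13 and 14, so their configuration is immaterial.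

Step 13
Reactants: 21 aldol adduct
Product: 23 ring A 2-alkylidene ketone (E/Z enone), via aldol methanesulfonate 22 (not isolated)
Conditions: MsCl, Et3N, CH2Cl2, 0 °C; then DBU, 23 °C
Reagents that add atoms: none
Why: Mesylation of the aldol hydroxyl and E1cB elimination with DBU give the exocyclic enone, since only the ring hydrogen next to the carbonyl is acidic enough to start the elimination.

Step 14
Reactants: 23 ring A 2-alkylidene ketone
Product: 24 saturated ring A ketone (2S,3S,4S)-configured at ring A
Conditions: [(Ph3P)CuH]6, H2O, benzene, 23 °C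
Reagents that add atoms: none
Why: Stryker reduction (conjugate hydride transfer from [(Ph3P)CuH]6) reduces the enone alone among four alkenes, and protonation of the resulting enolate from the axial direction opposite the axial ring methyl puts the tether equatorial, cis to the methyl and the silyloxy group, which is also the more stable epimer at this enolisable centre.

Step 15
Reactants: 24 saturated ring A ketone
Product: 25 exocyclic methylene silyl ether (full carbon skeleton with dimethoxyarene)
Conditions: Ph3PCH3Br, KOtBu, toluene, 90 °C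
Reagents that add atoms: methyltriphenylphosphonium bromide, C[P+](c1ccccc1)(c1ccccc1)c1ccccc1.[Br-]
Why: Wittig methylenation of a 2-alkyl-3,3-disubstituted cyclohexanone is well known from 8-oxolabdane chemistry, and any enolisation under the basic conditions returns the equatorial epimer before the exocyclic alkene fixes the centre.

Step 16
Reactants: 25 exocyclic methylene silyl ether
Product: 27 hydroquinone silyl ether, via benzoquinone silyl ether 26 (not isolated)
Conditions: (NH4)2Ce(NO3)6, MeCN/H2O, 0 °C; then Na2S2O4, EtOAc/H2O, 23 °C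
Reagents that add atoms: water, O
Why: Oxidative demethylation of the 1,4-dimethoxyarene by (NH4)2Ce(NO3)6, a tetravalent cerium oxidant, gives the quinone within minutes, faster than isolated alkenes or the silyl ether react, and dithionite then reduces it to the hydroquinone.

Step 17
Reactants: 27 hydroquinone silyl ether
Product: 28 aryl monosulfate silyl ether (hydrogen sulfate on the phenol oxygen meta to the benzylic carbon)
Conditions: SO3·pyridine (1.1 equiv), pyridine, 0 °C; NaHCO3
Reagents that add atoms: sulfur trioxide–pyridine complex, O=S(=O)([O-])[n+]1ccccc1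
Why: O-Sulfation with SO3·pyridine should take place at the phenol flanked by two ring hydrogens and not at the one beside the neopentyl-type benzylic substituent, while the only aliphatic alcohol is still silylated.

Step 18
Reactants: 28 aryl monosulfate silyl ether
Product: 29 target, 4-hydroxy-3-{[(1R,2S,5R)-5-{2-[(1R,2S,3S)-3-hydroxy-2-methyl-6-methylidene-2-(4-methylpent-3-en-1-yl)cyclohexyl]ethyl}-1,2,5-trimethyl-1,2,3,4,5,6,7,8-octahydronaphthalen-1-yl]methyl}phenyl hydrogen sulfate
Conditions: Bu4NF, THF, 40 °C; Na+ ion exchange
Reagents that add atoms: none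
Why: Fluoride-mediated cleavage of the silyl ether releases the secondary alcohol under basic, non-hydrolytic conditions that aryl sulfate monoesters tolerate.

**Compound list**

1 | 2-methylcyclohex-2-en-1-one | CC1=CCCCC1=O | starting material
2 | trimethylaluminium | C[Al](C)C | starting material
3 | 2,5-dimethoxybenzyl bromide | COc1ccc(OC)c(CBr)c1 | starting material
4 | dimethyl{[(3S)-2,3-dimethylcyclohex-1-en-1-yl]oxy}aluminium (aluminium enolate, formed in the flask) | C[Al](C)OC1=C(C)[C@@H](C)CCC1 | intermediate
5 | lithium trimethyl{[(3S)-2,3-dimethylcyclohex-1-en-1-yl]oxy}aluminate (formed in the flask) | [Li+].C[Al-](C)(C)OC1=C(C)[C@@H](C)CCC1 | intermediate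
6 | ring C ketone (2R,3S)-2-(2,5-dimethoxybenzyl)-2,3-dimethylcyclohexan-1-one | O=C1CCC[C@H](C)[C@@]1(C)Cc1cc(OC)ccc1OC | intermediate
7 | enol triflate (5S,6R)-6-(2,5-dimethoxybenzyl)-5,6-dimethylcyclohex-1-en-1-yl trifluoromethanesulfonate | O=S(=O)(OC1=CCC[C@H](C)[C@@]1(C)Cc1cc(OC)ccc1OC)C(F)(F)F | intermediate
8 | diene 2-{[(1R,6S)-2-ethenyl-1,6-dimethylcyclohex-2-en-1-yl]methyl}-1,4-dimethoxybenzene | C=CC1=CCC[C@H](C)[C@@]1(C)Cc1cc(OC)ccc1OC | intermediate
9 | methacrolein (2-methylprop-2-enal) | C=C(C)C=O | starting material
10 | Diels–Alder aldehyde (1S,5R,6S,8aR)-5-(2,5-dimethoxybenzyl)-1,5,6-trimethyl-1,2,3,5,6,7,8,8a-octahydronaphthalene-1-carbaldehyde (the 8a-epimer is equally serviceable) | O=C[C@@]1(C)CCC=C2[C@H]1CC[C@H](C)[C@@]2(C)Cc1cc(OC)ccc1OC | intermediate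
11 | ring-fusion alkene aldehyde (1S,5R,6S)-5-(2,5-dimethoxybenzyl)-1,5,6-trimethyl-1,2,3,4,5,6,7,8-octahydronaphthalene-1-carbaldehyde | O=C[C@@]1(C)CCCC2=C1CC[C@H](C)[C@@]2(C)Cc1cc(OC)ccc1OC | intermediate
12 | enol ether (1R,5R,6S)-5-(2,5-dimethoxybenzyl)-1-(2-methoxyethenyl)-1,5,6-trimethyl-1,2,3,4,5,6,7,8-octahydronaphthalene (E/Z; E drawn) | CO/C=C/[C@@]1(C)CCCC2=C1CC[C@H](C)[C@@]2(C)Cc1cc(OC)ccc1OC | intermediate
13 | homologated aldehyde 2-[(1R,5R,6S)-5-(2,5-dimethoxybenzyl)-1,5,6-trimethyl-1,2,3,4,5,6,7,8-octahydronaphthalen-1-yl]acetaldehyde | O=CC[C@@]1(C)CCCC2=C1CC[C@H](C)[C@@]2(C)Cc1cc(OC)ccc1OC | intermediate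
14 | (S)-2-methylcyclohex-2-en-1-ol | CC1=CCCC[C@@H]1O | intermediate
15 | tert-butyldimethyl{[(1S)-2-methylcyclohex-2-en-1-yl]oxy}silane | CC1=CCCC[C@@H]1O[Si](C)(C)C(C)(C)C | intermediate
16 | (S)-4-[(tert-butyldimethylsilyl)oxy]-3-methylcyclohex-2-en-1-one | O=C1C=C(C)[C@@H](O[Si](C)(C)C(C)(C)C)CC1 | intermediate
17 | 5-bromo-2-methylpent-2-ene | CC(C)=CCCBr | starting material
18 | (4-methylpent-3-en-1-yl)magnesium bromide (formed in the flask) | CC(C)=CCC[Mg]Br | intermediate
19 | ring A silyl enol ether (3S,4S)-4-[(tert-butyldimethylsilyl)oxy]-3-methyl-3-(4-methylpent-3-en-1-yl)-1-[(trimethylsilyl)oxy]cyclohex-1-ene | C[Si](C)(C)OC1=C[C@](C)(CCC=C(C)C)[C@@H](O[Si](C)(C)C(C)(C)C)CC1 | intermediate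
20 | ring A lithium enolate, lithium (3S,4S)-4-[(tert-butyldimethylsilyl)oxy]-3-methyl-3-(4-methylpent-3-en-1-yl)cyclohex-1-en-1-olate (formed in the flask) | [Li+].[O-]C1=C[C@](C)(CCC=C(C)C)[C@@H](O[Si](C)(C)C(C)(C)C)CC1 | intermediate
21 | aldol adduct (3S,4S)-4-[(tert-butyldimethylsilyl)oxy]-2-{2-[(1R,5R,6S)-5-(2,5-dimethoxybenzyl)-1,5,6-trimethyl-1,2,3,4,5,6,7,8-octahydronaphthalen-1-yl]-1-hydroxyethyl}-3-methyl-3-(4-methylpent-3-en-1-yl)cyclohexan-1-one (epimers at C-2 and at the carbinol carbon) | O=C1CC[C@H](O[Si](C)(C)C(C)(C)C)[C@@](C)(CCC=C(C)C)C1C(O)C[C@@]1(C)CCCC2=C1CC[C@H](C)[C@@]2(C)Cc1cc(OC)ccc1OC | intermediate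
22 | aldol methanesulfonate: 21 with the carbinol OH converted into OSO2CH3 (formed in the flask) | O=C1CC[C@H](O[Si](C)(C)C(C)(C)C)[C@@](C)(CCC=C(C)C)C1C(OS(C)(=O)=O)C[C@@]1(C)CCCC2=C1CC[C@H](C)[C@@]2(C)Cc1cc(OC)ccc1OC | intermediate
23 | ring A 2-alkylidene ketone (3S,4S)-4-[(tert-butyldimethylsilyl)oxy]-2-{2-[(1R,5R,6S)-5-(2,5-dimethoxybenzyl)-1,5,6-trimethyl-1,2,3,4,5,6,7,8-octahydronaphthalen-1-yl]ethylidene}-3-methyl-3-(4-methylpent-3-en-1-yl)cyclohexan-1-one (E/Z) | O=C1CC[C@H](O[Si](C)(C)C(C)(C)C)[C@@](C)(CCC=C(C)C)C1=CC[C@@]1(C)CCCC2=C1CC[C@H](C)[C@@]2(C)Cc1cc(OC)ccc1OC | intermediate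
24 | saturated ring A ketone (2S,3S,4S)-4-[(tert-butyldimethylsilyl)oxy]-2-{2-[(1R,5R,6S)-5-(2,5-dimethoxybenzyl)-1,5,6-trimethyl-1,2,3,4,5,6,7,8-octahydronaphthalen-1-yl]ethyl}-3-methyl-3-(4-methylpent-3-en-1-yl)cyclohexan-1-one | O=C1CC[C@H](O[Si](C)(C)C(C)(C)C)[C@@](C)(CCC=C(C)C)[C@@H]1CC[C@@]1(C)CCCC2=C1CC[C@H](C)[C@@]2(C)Cc1cc(OC)ccc1OC | intermediate
25 | exocyclic methylene silyl ether tert-butyl{[(1S,2S,3R)-3-{2-[(1R,5R,6S)-5-(2,5-dimethoxybenzyl)-1,5,6-trimethyl-1,2,3,4,5,6,7,8-octahydronaphthalen-1-yl]ethyl}-2-methyl-4-methylidene-2-(4-methylpent-3-en-1-yl)cyclohexyl]oxy}dimethylsilane | C=C1CC[C@H](O[Si](C)(C)C(C)(C)C)[C@@](C)(CCC=C(C)C)[C@@H]1CC[C@@]1(C)CCCC2=C1CC[C@H](C)[C@@]2(C)Cc1cc(OC)ccc1OC | intermediate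
26 | benzoquinone silyl ether: 25 with the dimethoxyarene turned into the 2-substituted 1,4-benzoquinone (formed in the flask) | C=C1CC[C@H](O[Si](C)(C)C(C)(C)C)[C@@](C)(CCC=C(C)C)[C@@H]1CC[C@@]1(C)CCCC2=C1CC[C@H](C)[C@@]2(C)CC1=CC(=O)C=CC1=O | intermediate
27 | hydroquinone silyl ether: 25 with both OCH3 replaced by OH | C=C1CC[C@H](O[Si](C)(C)C(C)(C)C)[C@@](C)(CCC=C(C)C)[C@@H]1CC[C@@]1(C)CCCC2=C1CC[C@H](C)[C@@]2(C)Cc1cc(O)ccc1O | intermediate
28 | aryl monosulfate silyl ether: 27 with OSO3H on the phenol oxygen meta to the benzylic carbon (para to the free OH) | C=C1CC[C@H](O[Si](C)(C)C(C)(C)C)[C@@](C)(CCC=C(C)C)[C@@H]1CC[C@@]1(C)CCCC2=C1CC[C@H](C)[C@@]2(C)Cc1cc(OS(=O)(=O)O)ccc1O | intermediate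
29 | 4-hydroxy-3-{[(1R,2S,5R)-5-{2-[(1R,2S,3S)-3-hydroxy-2-methyl-6-methylidene-2-(4-methylpent-3-en-1-yl)cyclohexyl]ethyl}-1,2,5-trimethyl-1,2,3,4,5,6,7,8-octahydronaphthalen-1-yl]methyl}phenyl hydrogen sulfate (CNP0426156.3) | C=C1CC[C@H](O)[C@@](C)(CCC=C(C)C)[C@@H]1CC[C@@]1(C)CCCC2=C1CC[C@H](C)[C@@]2(C)Cc1cc(OS(=O)(=O)O)ccc1O | target

**Step count and risks**

Total step count: 18. Longest linear sequence: 14 steps (steps 1–7, then 12–18); the ring A branch (steps 8–11) is 4 steps and joins at step 12.

Steps most likely to fail:

1. Step 4. The crowded diene may react slowly while methacrolein polymerises, the enal may add in the reversed orientation, or the catalyst may not override the facial bias of the chiral diene, giving poor selectivity at the formyl-bearing carbon. Fallback: control of this centre is handed from the catalyst to separation of diastereomers. Setting out from diene 8, the cycloaddition is run with the stronger achiral Lewis acid EtAlCl2 in CH2Cl2 at −78 °C, which should give aldehyde 10 together with its epimer at the formyl-bearing carbon, the (1R)-adduct F1. The mixture is isomerised as in step 5. Because ring C is already enantiopure, the product 11 and the (1R)-configured tetrasubstituted aldehyde F2 are diastereomers and are separated by chromatography, so the route is rejoined at 11.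

2. Step 5. The ring-fusion cation may be captured by the electron-rich arene (Friedel–Crafts closure to an indane), may suffer 1,2-shifts from the neighbouring quaternary carbons, or the equilibration may stop short. Fallback: the alkene is moved through an allyl anion instead of a cation. Setting out from 10, NaBH4 in MeOH gives the neopentyl alcohol F3. KOtBu in DMSO at 70 °C removes the allylic ring-fusion hydrogen and reprotonates at the former alkene CH, giving the tetrasubstituted alkene alcohol F4. Dess–Martin oxidation returns aldehyde 11.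

3. Step 17. Sulfation may not discriminate enough between the two phenols (reaction at both, or at the hindered one), giving ionic mixtures that are hard to separate. Fallback: the sulfate is introduced as a neutral, chromatographable diester. Setting out from hydroquinone 27, the bulkier electrophile 2,2,2-trichloroethyl chlorosulfate with Et3N and DMAP in THF at 0 °C should give the aryl trichloroethyl sulfate F5, which can be purified from any regioisomer or bis-adduct on silica. Zn dust and HCO2NH4 in MeOH then unmask the sulfate monoester, rejoining the route at 28.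

Further compounds
F1 | step 4 | (1R,5R,6S,8aR)-5-(2,5-dimethoxybenzyl)-1,5,6-trimethyl-1,2,3,5,6,7,8,8a-octahydronaphthalene-1-carbaldehyde (epimer of 10 at the formyl-bearing carbon) | O=C[C@]1(C)CCC=C2[C@H]1CC[C@H](C)[C@@]2(C)Cc1cc(OC)ccc1OC
F2 | step 4 | (1R,5R,6S)-5-(2,5-dimethoxybenzyl)-1,5,6-trimethyl-1,2,3,4,5,6,7,8-octahydronaphthalene-1-carbaldehyde (epimer of 11 at the formyl-bearing carbon) | O=C[C@]1(C)CCCC2=C1CC[C@H](C)[C@@]2(C)Cc1cc(OC)ccc1OC
F3 | step 5 | [(1S,5R,6S,8aR)-5-(2,5-dimethoxybenzyl)-1,5,6-trimethyl-1,2,3,5,6,7,8,8a-octahydronaphthalen-1-yl]methanol | OC[C@@]1(C)CCC=C2[C@H]1CC[C@H](C)[C@@]2(C)Cc1cc(OC)ccc1OC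
F4 | step 5 | [(1S,5R,6S)-5-(2,5-dimethoxybenzyl)-1,5,6-trimethyl-1,2,3,4,5,6,7,8-octahydronaphthalen-1-yl]methanol | OC[C@@]1(C)CCCC2=C1CC[C@H](C)[C@@]2(C)Cc1cc(OC)ccc1OC
F5 | step 17 | aryl 2,2,2-trichloroethyl sulfate: 27 with OSO2OCH2CCl3 on the phenol oxygen meta to the benzylic carbon | C=C1CC[C@H](O[Si](C)(C)C(C)(C)C)[C@@](C)(CCC=C(C)C)[C@@H]1CC[C@@]1(C)CCCC2=C1CC[C@H](C)[C@@]2(C)Cc1cc(OS(=O)(=O)OCC(Cl)(Cl)Cl)ccc1O
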